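## Retrosynthetic overview

1. Rings: both benzene rings are bought; the cyclopropane and the γ-lactone close together in one operation from phosphonoacetate 1 and (R)-epichlorohydrin 2 (1 + 2 → 3 → 4 → 5). The cyclopropane is cleaved later; the lactone is the ring of the target.
2. Stereocentre: C4 of the target is the CH carbon of 2, relayed through one SN2 inversion in that cascade and never touched again.
3. Exocyclic C=C (last bond made): Horner–Wadsworth–Emmons disconnection to a lactone phosphonate anion and syringaldehyde 6, carried as its acetal 7.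
4. Benzylic CH2–aryl bond: cyclopropane-opening (homoconjugate) addition of the aryl Grignard reagent (bromide 8 → 9) to 5; the enolate 10 it releases is the olefination partner, so 5 + 9 + 7 → 10 → 11 → 12 in one flask.

Assumption: operations run in one flask without isolation (Grignard formation, ring opening, olefination, acidic quench) are counted as one step.

## Route

Step 1
Reactants: 1 triethyl phosphonoacetate; 2 (R)-epichlorohydrin
Product: 5 diethyl [(1R,5S)-2-oxo-3-oxabicyclo[3.1.0]hexan-1-yl]phosphonate, via transposed epoxide 3 (not isolated), via cyclopropane alkoxide 4 (not isolated)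
Conditions: NaOEt (1.05 equiv), 1 (1.1 equiv), EtOH, 0 °C → reflux, 16 h; AcOH quench
Reagents that add atoms: none
Why: Proposed new method: the established malonate/epichlorohydrin cyclopropane–lactone cascade (closest known reaction type) carried out with a phosphonoacetate carbanion instead; the sodium salt of 1 opens the epoxide of 2 at its CH2 terminus (SN2), the chlorohydrin alkoxide re-closes to the transposed epoxide 3 (intramolecular Williamson), the phosphonate-stabilised carbanion then opens that epoxide at its CH carbon in a 3-exo-tet alkylation with clean inversion to give cyclopropane 4 with the flat ester rather than the bulkier phosphoryl group cis to the CH2O− arm, and that alkoxide lactonises on the cis ester (5-exo-trig acyl substitution), so both rings close in one flask, the single stereocentre of 2 becomes C5 of 5 through one defined inversion, and C1 is fixed because the ring fusion can only be cis.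

Step 2
Reactants: 6 syringaldehyde
Product: 7 4-(1-ethoxyethoxy)-3,5-dimethoxybenzaldehyde (racemic at the acetal carbon)
Conditions: ethyl vinyl ether (3 equiv), PPTS (5 mol%), CH2Cl2, rt; NaHCO3 wash, used crude
Reagents that add atoms: ethyl vinyl ether, C=COCC
Why: Acid-catalysed addition of the phenol O–H across the vinyl ether (1-ethoxyethyl acetal protection) has no co-product, masks the acidic phenol that would otherwise quench the enolate of step 3, and creates only an inconsequential racemic acetal centre that is removed again.

Step 3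
Reactants: 5 diethyl [(1R,5S)-2-oxo-3-oxabicyclo[3.1.0]hexan-1-yl]phosphonate; 7 4-(1-ethoxyethoxy)-3,5-dimethoxybenzaldehyde; 8 5-bromo-1,2,3-trimethoxybenzene
Product: 12 (3E,4R)-3-[(4-hydroxy-3,5-dimethoxyphenyl)methylidene]-4-[(3,4,5-trimethoxyphenyl)methyl]oxolan-2-one, via aryl Grignard reagent 9 (not isolated), via magnesium phosphonoenolate 10 (not isolated), via acetal-protected benzylidene lactone 11 (not isolated)
Conditions: 8 (1.3 equiv), Mg, THF, 45 °C; added to 5, CuI (10 mol%), THF, −30 → 0 °C; then 7 (1.6 equiv), 0 → 60 °C; then 1 M HCl, rt, 1 h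
Reagents that add atoms: none
Why: Proposed new method: a telescoped homo-Michael/Horner–Wadsworth–Emmons sequence whose closest known reaction types are the CuI-catalysed Grignard opening of the malonate-derived bicyclic cyclopropane lactone, the tandem conjugate addition/olefination of 2-phosphonoacrylates and magnesium-mediated E-selective HWE reactions; the arylcopper species formed from 9 attacks the unhindered cyclopropane CH2 (C6) in an SN2 sense and expels the doubly stabilised phosphonate–lactone enolate, so C5 of 5 becomes C4 of the product with its four bonds untouched, the chelated bromomagnesium phosphonoenolate 10 then adds reversibly to aldehyde 7 and loses diethyl phosphate by syn-elimination under thermodynamic control to give the E alkene (aryl anti to the lactone carbonyl), and the acidic quench hydrolyses the aryl 1-ethoxyethyl acetal to the free phenol without touching the lactone or the aryl methyl ethers.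

## Compound list

1 | triethyl phosphonoacetate (ethyl 2-(diethoxyphosphoryl)acetate) | CCOC(=O)CP(=O)(OCC)OCC | starting material
2 | (R)-epichlorohydrin, (2R)-2-(chloromethyl)oxirane | ClC[C@H]1CO1 | starting material
3 | ethyl 2-(diethoxyphosphoryl)-3-[(2R)-oxiran-2-yl]propanoate (both epimers at C2; present as its sodium enolate) | CCOC(=O)C(C[C@@H]1CO1)P(=O)(OCC)OCC | intermediate
4 | ethyl (1R,2S)-1-(diethoxyphosphoryl)-2-(hydroxymethyl)cyclopropane-1-carboxylate (CH2OH cis to the ester; present as its sodium alkoxide) | OC[C@@H]1C[C@@]1(C(=O)OCC)P(=O)(OCC)OCC | intermediate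
5 | diethyl [(1R,5S)-2-oxo-3-oxabicyclo[3.1.0]hexan-1-yl]phosphonate (cis-fused cyclopropane lactone) | O=C1OC[C@@H]2C[C@]12P(=O)(OCC)OCC | intermediate
6 | syringaldehyde (4-hydroxy-3,5-dimethoxybenzaldehyde) | COc1cc(C=O)cc(OC)c1O | starting material
7 | 4-(1-ethoxyethoxy)-3,5-dimethoxybenzaldehyde (racemic acetal carbon) | CCOC(C)Oc1c(OC)cc(C=O)cc1OC | intermediate
8 | 5-bromo-1,2,3-trimethoxybenzene | COc1cc(Br)cc(OC)c1OC | starting material
9 | 3,4,5-trimethoxyphenylmagnesium bromide | COc1cc([Mg]Br)cc(OC)c1OC | intermediate
10 | bromomagnesium enolate of diethyl {(4S)-2-oxo-4-[(3,4,5-trimethoxyphenyl)methyl]oxolan-3-yl}phosphonate (same spatial arrangement at C4 as in 12; the descriptor is S only because phosphorus raises the priority of C3) | CCOP(=O)(OCC)C1=C(O[Mg]Br)OC[C@@H]1Cc2cc(OC)c(OC)c(OC)c2 | intermediate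
11 | (3E,4R)-3-{[4-(1-ethoxyethoxy)-3,5-dimethoxyphenyl]methylidene}-4-[(3,4,5-trimethoxyphenyl)methyl]oxolan-2-one (both acetal epimers) | CCOC(C)Oc1c(OC)cc(/C=C2/C(=O)OC[C@@H]2Cc3cc(OC)c(OC)c(OC)c3)cc1OC | intermediate
12 | (3E,4R)-3-[(4-hydroxy-3,5-dimethoxyphenyl)methylidene]-4-[(3,4,5-trimethoxyphenyl)methyl]oxolan-2-one (CNP0198204.1) | COc1cc(/C=C2/C(=O)OC[C@@H]2Cc2cc(OC)c(OC)c(OC)c2)cc(OC)c1O | target

## Totals and risks

Total step count: 3.
Longest linear sequence: 2 steps (step 1 → step 3); step 2 is a one-step side branch that joins in step 3.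

Steps most likely to fail, most risky first:

**Step 1.** Two things can go wrong. The cyclopropane alkoxide may close on phosphorus (giving a cyclic phosphonate) instead of on the ester. Some direct displacement of chloride would give the enantiomer and erode the ee; about 93–97% ee is expected by analogy with malonate, to be upgraded by recrystallising 12. The fallback sets out from 2 and keeps the same two-ring cascade but with diethyl malonate (NaOEt, EtOH, reflux), which is established, to give ethyl (1S,5R)-2-oxo-3-oxabicyclo[3.1.0]hexane-1-carboxylate F1. Opening F1 with Grignard reagent 9 (CuI cat., THF, −30 °C) gives ethyl (3S,4R)-2-oxo-4-[(3,4,5-trimethoxyphenyl)methyl]oxolane-3-carboxylate F2. Krapcho dealkoxycarbonylation (LiCl, wet DMSO, 140 °C) gives (4R)-4-[(3,4,5-trimethoxyphenyl)methyl]oxolan-2-one F3. Its lithium enolate (LDA, THF, −78 °C) adds to 7 to give the trans aldol (3S,4R)-3-{[4-(1-ethoxyethoxy)-3,5-dimethoxyphenyl](hydroxy)methyl}-4-[(3,4,5-trimethoxyphenyl)methyl]oxolan-2-one F4. MsCl/Et3N converts it into the benzylic methanesulfonate F5, and DBU eliminates this (E1cB) to 11, where the route is rejoined; the 1 M HCl treatment of step 3 then gives 12. Acid-mediated dehydration is avoided because the benzylic cation would cyclise onto the trimethoxyphenyl ring.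

**Step 3.** The magnesium aldolate of a fully substituted phosphonate carbanion may collapse slowly with the electron-rich aldehyde, or give some Z isomer. The Z isomer can be removed by crystallisation or equilibrated with catalytic iodine. The fallback sets out from enolate 10, generated from 5 and 9 exactly as in step 3, and traps it with paraformaldehyde (THF, reflux). This olefination has no geometry issue and gives (4R)-3-methylidene-4-[(3,4,5-trimethoxyphenyl)methyl]oxolan-2-one F6. A Mizoroki–Heck arylation with commercial 4-bromo-2,6-dimethoxyphenol (Pd(OAc)2, P(o-tol)3, NaOAc, DMF, 100 °C; zerovalent palladium formed in the flask) then installs the aryl group. Syn-carbopalladation followed by syn-β-hydride elimination from the new benzylic CH2 gives the E-benzylidene lactone, so the route is rejoined directly at 12. Acetate as base is chosen to limit migration of the double bond into the ring, which would destroy C4.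

**Step 2.** This is the least risky step. Acetal formation on the hindered, acidic phenol may be sluggish, or the aryl acetal of 7 may be shed on contact with magnesium salts at 60 °C, which would deactivate the aldehyde as its phenoxide. The fallback sets out from 6 and silylates it (TBSCl, imidazole, DMF, rt) to 4-[(tert-butyldimethylsilyl)oxy]-3,5-dimethoxybenzaldehyde F7. F7 is used in place of 7 with enolate 10 under the conditions of step 3, with a neutral NH4Cl quench, to isolate (3E,4R)-3-({4-[(tert-butyldimethylsilyl)oxy]-3,5-dimethoxyphenyl}methylidene)-4-[(3,4,5-trimethoxyphenyl)methyl]oxolan-2-one F8. F8 is cleaved with TBAF/AcOH (THF, 0 °C), returning to the route at 12 at the cost of one extra step.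

## Further compounds

F1 | step 1 | ethyl (1S,5R)-2-oxo-3-oxabicyclo[3.1.0]hexane-1-carboxylate | O=C1OC[C@@H]2C[C@]12C(=O)OCC
F2 | step 1 | ethyl (3S,4R)-2-oxo-4-[(3,4,5-trimethoxyphenyl)methyl]oxolane-3-carboxylate (3,4-trans) | CCOC(=O)[C@H]1C(=O)OC[C@@H]1Cc2cc(OC)c(OC)c(OC)c2
F3 | step 1 | (4R)-4-[(3,4,5-trimethoxyphenyl)methyl]oxolan-2-one | O=C1OC[C@H](Cc2cc(OC)c(OC)c(OC)c2)C1
F4 | step 1 | (3S,4R)-3-{[4-(1-ethoxyethoxy)-3,5-dimethoxyphenyl](hydroxy)methyl}-4-[(3,4,5-trimethoxyphenyl)methyl]oxolan-2-one (3,4-trans; carbinol and acetal epimers) | CCOC(C)Oc1c(OC)cc(C(O)[C@H]2C(=O)OC[C@@H]2Cc3cc(OC)c(OC)c(OC)c3)cc1OC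
F5 | step 1 | [4-(1-ethoxyethoxy)-3,5-dimethoxyphenyl]{(3S,4R)-2-oxo-4-[(3,4,5-trimethoxyphenyl)methyl]oxolan-3-yl}methyl methanesulfonate | CCOC(C)Oc1c(OC)cc(C(OS(C)(=O)=O)[C@H]2C(=O)OC[C@@H]2Cc3cc(OC)c(OC)c(OC)c3)cc1OC
F6 | step 3 | (4R)-3-methylidene-4-[(3,4,5-trimethoxyphenyl)methyl]oxolan-2-one | C=C1C(=O)OC[C@@H]1Cc2cc(OC)c(OC)c(OC)c2
F7 | step 2 | 4-[(tert-butyldimethylsilyl)oxy]-3,5-dimethoxybenzaldehyde | COc1cc(C=O)cc(OC)c1O[Si](C)(C)C(C)(C)C
F8 | step 2 | (3E,4R)-3-({4-[(tert-butyldimethylsilyl)oxy]-3,5-dimethoxyphenyl}methylidene)-4-[(3,4,5-trimethoxyphenyl)methyl]oxolan-2-one | COc1cc(/C=C2/C(=O)OC[C@@H]2Cc3cc(OC)c(OC)c(OC)c3)cc(OC)c1O[Si](C)(C)C(C)(C)C
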